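We read this flask at the moment when 50% of the Z is converted, and we want to know what the catalyst is doing then.

Z 0.21 M; X 1.00 equiv; E 5 mol%

    Z + X + E ⇌ E + G (K1 = 140 L mol⁻¹, k1 = 65.6 L² mol⁻² s⁻¹)
    2 E ⇌ E2, settled at all times (K2 = 21600 L mol⁻¹)

- for a step with 2 of a species take k times the square, and two of it per event
- a form made of two catalysts counts as two
- charge of Z (flask): 0.21 M

- the form that holds most of the catalyst when 50% of the Z are converted (E2 / E)
- its share of the catalyst then
- apparent order in X when 50% of the Z are converted (percent change of the rate of making G for one percent more X charged)
- factor on the rate of making G when 50% of the Z are converted if E is charged twice over

The catalyst charged is 0.0105 M, and each E2 counts as two catalysts, so free E plus E2 counted double equals that charge. Its balance folds into one number, 227: the pairing number, the constant of the pairing step times the catalyst charged. It tells how far the charge stands above the concentration scale of pairing, and it holds neither Z nor X. The balance says that the square of the free share equals the paired share divided by 2 times the pairing number. Since that number is far above one, we first take the paired share as one, which gives a free share of 4.70%. Putting the paired share this leaves back into the balance gives 4.58%. So nearly all of the catalyst is paired: the main form is E2, with 95.4%. At a given conversion the rate follows cE. With E charged twice over, the pairing number is 454, the same two steps give a free share of 3.26%, and the rate is multiplied by 1.42.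

One number is not enough for the order in X: the pairing number holds no X. At fixed conversion the rate goes as cZ times cX, minus cG over 140 L mol⁻¹. More X charged raises cX by the whole extra amount, and that gives 2.15.

The forecast gives E2 at 95.4% (from 94.5% to 96.5%), an order of 2.15 (from 1 to 2.3) and a factor of 1.42 (from 1.38 to 1.46), on the ground that “free E scales roughly as the square root of the charge”.

The simulation gives E2 at 95.4%, an order of 2.1 and a factor of 1.42, so the forecast stands.

In this flask the share of E2 still reads 95.4% at 394 s, as the pairing number 227 leads us to expect, while the rate at that later point is 0.28 of the rate at 50% conversion. In a second flask with twice the E, the pairing number is 454, our free shares put the time to 50% conversion at 0.702 of the first flask's time, and the run reads 0.702.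

The constants are made up; the flask was simulated.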